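- The constants of this enzyme are hidden, so two earlier runs, elm and birch, have to stand in for them. In the proposed scheme, free enzyme turns starting material into target and second substrate into second product, while starting material can also meet target to give side product.

| flask | starting material | second substrate | free enzyme | temperature | remark | time |
|---|---|---|---|---|---|---|
| elm | 16 mM | 11 mM | 3.2 µM | −25 °C | run made earlier |  |
| birch | 16 mM | 18 mM | 3.2 µM | 8 °C | run made earlier |  |
| Tuesday's | 16 mM | 8.00 mM | 3.2 µM | −20 °C |  | 6.0 d |
| Monday's | 16 mM | 8.00 mM | 3.2 µM | 0 °C |  | 6.0 d |
| Thursday's | 16 mM | 8.00 mM | 3.2 µM | 20 °C |  | 6.0 d |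
| Sunday's | 16 mM | 8.00 mM | 3.2 µM | −40 °C |  | 6.0 d |

elm run (percent of the starting material charged)

| time / d | target / % | starting material / % |
|---|---|---|
| 0.625 | 1.2 | 101.5 |
| 1.67 | 0.3 | 98.7 |
| 3.00 | 1.3 | 100.4 |
| 5.00 | 1.1 | 100.5 |
| 8.00 | 2.1 | 97.1 |

birch run (percent of the starting material charged)

| time / h | target / % | starting material / % |
|---|---|---|
| 4.00 | 4.6 | 96.2 |
| 6.00 | 5.3 | 93.5 |
| 12.0 | 10.6 | 87.3 |
| 25.0 | 19.0 | 76.7 |
| 50.0 | 41.5 | 55.6 |

(each reading ± 1 percentage point)

* the flask that comes out highest in amount of target, in percent of the starting material charged, or "all alike" when all lie within 1.5 percentage points (Tuesday's / Monday's / Thursday's / Sunday's / all alike)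
* target at the end, in percent of the starting material charged, Tuesday's
* target at the end, in percent of the starting material charged, Monday's
* target at the end, in percent of the starting material charged, Thursday's
* target at the end, in percent of the starting material charged, Sunday's

- percent here means starting material units held: one side product counts as two
- what may be going on: free enzyme -> unfolded enzyme; starting material + free enzyme <-> complex A; complex A -> free enzyme + target; second substrate + free enzyme <-> complex B; complex B -> free enzyme + second product; starting material + target -> side product

- Time is the first setting. By hand, a steady flask makes target in proportion to time, so one quantity describes it: the clearing time, the time the charge would last at the pace of the last reading. Birch gives 5.02 d. Elm gives 381 d, a rough reading, with a scatter of 1 percentage point on 2.1 %.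
- Temperature is the second setting. Two runs give two points, so a straight line on a logarithmic scale between −25 °C and 8 °C is an assumption; it gives the doubling step, 5.28 K, the warming that halves the clearing time, a value read from scattered readings.
- Counting from birch, the clearing times are 2730 d for Sunday's, 198 d for Tuesday's, 14.3 d for Monday's and 1.04 d for Thursday's.
- Against 6.0 d, this reckoning of my own gives 0.220 %, 3.03 % and 42.0 % for Sunday's, Tuesday's and Monday's. Thursday's should clear within the time.
- Second substrate is the third setting. By hand, a smaller charge holds less enzyme as complex B and should shorten the clearing time. Elm and birch change temperature together with it, so its share stays unread, and these reckoned yields may lean low.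
- The small correction for Thursday's is the gap in the birch balance, 2.9 points at the last reading, a difference of two scattered readings, assumed here to be side product and to carry over to Thursday's. Subtracted from the full charge, it leaves 97.1 % of target.
- The forecast gives 0.2 %, 3 %, 50 % and 80 % for Sunday's, Tuesday's, Monday's and Thursday's, and names Thursday's. It calls Thursday's “near completion unless unfolding intervenes”. Its Thursday's number, lower than mine, is what first-order decay to completion through the last birch reading gives.

    free enzyme → unfolded enzyme (k = 4.60 × 10⁻⁸ s⁻¹, Ea = 227 kJ mol⁻¹)
    starting material + free enzyme ⇌ complex A (K = 78.0 L mol⁻¹, k = 89.0 L mol⁻¹ s⁻¹, Ea = 47.0 kJ mol⁻¹, ΔH = −53.0 kJ mol⁻¹)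
    complex A → free enzyme + target (k = 0.100 s⁻¹, Ea = 83.0 kJ mol⁻¹)
    second substrate + free enzyme ⇌ complex B (K = 94.0 L mol⁻¹, k = 53.0 L mol⁻¹ s⁻¹, Ea = 49.0 kJ mol⁻¹, ΔH = −13.0 kJ mol⁻¹)
    complex B → free enzyme + second product (k = 0.300 s⁻¹, Ea = 81.0 kJ mol⁻¹)
    starting material + target → side product (k = 2.70 × 10⁻⁵ L mol⁻¹ s⁻¹, Ea = 67.0 kJ mol⁻¹)
    (constants at 20 °C)

- The flasks give 0.159 %, 4.40 %, 58.8 % and 97.4 % in that order, with Thursday's highest. Thursday's ends with starting material at 0 %, as its clearing time of 1.04 d led one to expect. The largest single effect on the difference between Thursday's and Sunday's is what temperature does to the making of free enzyme and target from complex A: without it, that difference stands at −0.08 points instead of 97 points. Thursday's charge held at −5 °C reckons, with the same doubling step, to a clearing time of 27.7 d and 21.7 % of target, and that flask stands at 33.7 %.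

The earlier runs and the new flask were generated by integration with made-up constants; the scatter is artificial.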